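**Remark.** Labdane numbering is used for every compound (C17 = methylene carbon on C8, C18 = methyl on C4, C19 = formyl carbon on C4, C20 = methyl on C10). The target is (3S,4R,5R,9S,10R): 3β-OAc, 4β-CHO, 5α-H, 9α-H, 10β-CH3. TBDPS = tert-butyldiphenylsilyl.

## Retrosynthetic overview

1. The 3-OAc / 19-CHO / 18-CH3 array of ring A is traced back to the ring-A β-keto ester 18 (C3 ketone, C4–CO2tBu); C4 methylation and C3 reduction are both steered by the axial C20 methyl.
2. Key disconnection (step 9): ring A is cut at C1–C10 and C3–C4. C1–C2–C3 is methyl acrylate, C10 is a tertiary radical released from the cesium oxalate of a monocyclic ring-B alcohol, and C4 is the α-carbon of a tert-butyl acetate arm on C5. A Giese addition is followed in the same flask by Dieckmann closure, a [3+3] annulation at the most hindered carbon.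
3. Enabling feature: C10 is the fully substituted ring-fusion carbon flanked by C5 and C9, whose cis substituents leave only its α face open. C3 (carbinol) and C19 (formyl) are 1,3-related through quaternary C4, so ring A holds a β-dicarbonyl (Claisen) retron with C1 β to the C3 carbonyl.
4. Ring B is formed first (step 7) by a carbonyl-ene cyclisation (C9–C10) of an acyclic methyl ketone built on the farnesol chain (C5–C9, C11–C17); this step also delivers the C8=C17 methylene and the C10 carbinol. The C5 stereocentre comes from a rhodium-catalysed asymmetric vinyl addition. Order: ring B, then ring A.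

Key step: step 9

## Route

Step 1
Reactants: 1 (2E,6E)-farnesol; 2 tert-butyl(chloro)diphenylsilane
Product: 3 (2E,6E)-farnesyl TBDPS ether
Conditions: imidazole, DMF, 0 °C to rt
Reagents that add atoms: tert-butyl(chloro)diphenylsilane (2), CC(C)(C)[Si](Cl)(c1ccccc1)c1ccccc1
Why: Imidazole-mediated O-silylation of the primary allylic alcohol masks C15–OH with a group that should survive Lewis acid, alkoxide, hydride and oxidant until step 14; no stereocentre is involved.

Step 2
Reactants: 3 (2E,6E)-farnesyl TBDPS ether
Product: 5 (2E,6E)-10,11-epoxyfarnesyl TBDPS ether, via bromohydrin 4 (not isolated)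
Conditions: NBS, THF/H2O, 0 °C; then K2CO3, MeOH, rt
Reagents that add atoms: water, O; N-bromosuccinimide, O=C1CCC(=O)N1Br (bromine only in 4)
Why: Bromohydrin formation in aqueous THF should occur selectively at the terminal trisubstituted alkene (the 2,3-alkene is deactivated by the allylic oxygen) and base then closes the epoxide; the new stereocentre is racemic and is destroyed in step 3.

Step 3
Reactants: 5 (2E,6E)-10,11-epoxyfarnesyl TBDPS ether
Product: 6 (4E,8E)-10-(TBDPS-oxy)-4,8-dimethyldeca-4,8-dienal
Conditions: H5IO6, THF/H2O, 0 °C to rt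
Reagents that add atoms: none
Why: Periodic acid hydrolyses the epoxide to the glycol and cleaves it (glycol cleavage), giving the C5 aldehyde with loss of acetone while the trisubstituted alkenes and the silyl ether stay intact.

Step 4
Reactants: 6 (4E,8E)-10-(TBDPS-oxy)-4,8-dimethyldeca-4,8-dienal; 7 tert-butyl 2-(diethoxyphosphoryl)acetate
Product: 8 tert-butyl (2E,6E,10E)-12-(TBDPS-oxy)-6,10-dimethyldodeca-2,6,10-trienoate
Conditions: NaH, THF, 0 °C to rt
Reagents that add atoms: tert-butyl 2-(diethoxyphosphoryl)acetate (7), CCOP(=O)(CC(=O)OC(C)(C)C)OCC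
Why: Horner–Wadsworth–Emmons olefination with a stabilised phosphonate should give the E-enoate and installs C4 and C19 as a tert-butyl ester, chosen because it is a poor acyl acceptor in step 9.

Step 5
Reactants: 8 tert-butyl trienoate; 9 potassium trifluoro(vinyl)borate
Product: 10 tert-butyl (3S,6E,10E)-12-(TBDPS-oxy)-6,10-dimethyl-3-vinyldodeca-6,10-dienoate
Conditions: [Rh(cod)2]PF6 (3 mol %), (R)-BINAP (3.3 mol %), toluene/H2O 20:1, 105 °C
Reagents that add atoms: potassium trifluoro(vinyl)borate (9), [K+].C=C[B-](F)(F)F
Why: Hayashi–Miyaura reaction (rhodium-catalysed asymmetric 1,4-addition of an alkenyl trifluoroborate to a β-alkyl E-enoate); the (R)-BINAP–rhodium complex is expected, by analogy with E-enones, to deliver vinyl to the face that sets C5 as 3S (the antipodal ligand would give 3R), the isolated trisubstituted alkenes being inert.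

Step 6
Reactants: 10 tert-butyl (3S)-3-vinyl ester
Product: 11 tert-butyl (3S,6E,10E)-3-acetyl-12-(TBDPS-oxy)-6,10-dimethyldodeca-6,10-dienoate
Conditions: PdCl2 (10 mol %), CuCl, O2 (1 atm), DMF/H2O 7:1, rt
Reagents that add atoms: water, O
Why: Tsuji–Wacker oxidation, in which Markovnikov hydroxypalladation occurs only at the monosubstituted alkene, turns the vinyl group into the acetyl group (C10 carbonyl, C20 methyl) without touching C5 or the trisubstituted alkenes.

Step 7
Reactants: 11 tert-butyl (3S)-3-acetyl ester
Product: 12 ring-B cyclohexanol (C10 tertiary alcohol, C8=C17 methylene, C5 arm and C9 side chain cis)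
Conditions: Me2AlCl (2.2 equiv), CH2Cl2, −78 to 0 °C; aqueous Rochelle salt
Reagents that add atoms: none
Why: Lewis-acid-promoted intramolecular carbonyl-ene reaction with the ene tethered through its disubstituted carbon: the aluminium-bound ketone carbon C10 bonds to the less substituted alkene carbon C9 through a chair transition state in which the C5 arm and, because the alkene is E, the side chain are equatorial (hence cis on ring B), while a hydrogen of the C17 methyl passes to oxygen and leaves the exocyclic C8=C17 alkene; the C10 configuration (hydroxyl axial expected) does not matter because C10 becomes a radical in step 9.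

Step 8
Reactants: 12 ring-B cyclohexanol; 13 methyl chlorooxoacetate
Product: 15 cesium oxalate of cyclohexanol 12, via methyl oxalate 14 (not isolated)
Conditions: Et3N, DMAP (cat.), CH2Cl2, 0 °C to rt; then CsOH (1.0 equiv), THF/H2O, rt
Reagents that add atoms: methyl chlorooxoacetate (13), COC(=O)C(Cl)=O; cesium hydroxide, [Cs+].[OH-]
Why: Acylation of the tertiary alcohol by the very reactive half acid chloride and chemoselective saponification of the methyl oxalate (much faster than that of the tert-butyl ester) should give the bench-stable cesium alkyl oxalate, a known photoredox precursor of tertiary radicals; no stereocentre changes.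

Step 9
Reactants: 15 cesium oxalate; 16 methyl acrylate
Product: 18 ring-A β-keto ester (trans-decalin), via seco-diester 17 (not isolated)
Conditions: 16 (1.5 equiv), Ir[dF(CF3)ppy]2(dtbbpy)PF6 (1 mol %), DME/DMF 3:1, H2O (10 equiv), blue LEDs, 60 °C; then volatiles removed (toluene azeotrope), KOtBu (3 equiv), THF, 0 °C to rt; aq. NH4Cl
Reagents that add atoms: methyl acrylate (16), C=CC(=O)OC
Why: The photoexcited trivalent iridium complex oxidises the oxalate carboxylate, two molecules of CO2 are lost and the tertiary C10 radical adds to the terminal carbon of methyl acrylate (C1–C10), after which divalent iridium reduces the adduct radical to the ester enolate that water protonates to diester 17; with KOtBu the enolate of the tert-butyl acetate arm (C4) then attacks the methyl ester carbon (C3) and expels methoxide (C3–C4). The closest known reaction types are the decarboxylative Giese addition of tert-alkyl oxalates to acrylates, which makes quaternary carbons, and the Dieckmann condensation, so the sequence is a radical Michael–Dieckmann [3+3] annulation. Ring A closes by 6-exo-trig attack of the C4 enolate on the C3 ester carbonyl, and because the C1 and C4 arms are both equatorial on the ring-B chair only the trans-decalin can form. The C10 stereocentre is set under substrate control: the planar radical is flanked by C5 and C9, whose substituents are cis and cover the β face, so the acrylate should enter from the α face and the C20 methyl ends axial; C4 stays epimerisable and is fixed in step 10. The step needs the intermolecular addition to outrun 6-endo capture of the radical by the C13=C14 alkene, which the excess of the unhindered, electron-poor acrylate should secure, and it needs Claisen closure in the C4-to-C3 sense, which is secured because a tert-butyl ester is a poor acyl acceptor while the methyl ester is a good one and the resulting β-keto ester is deprotonated irreversibly.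

Step 10
Reactants: 18 ring-A β-keto ester; 19 iodomethane
Product: 20 tert-butyl 15-(TBDPS-oxy)-3-oxolabda-8(17),13E-dien-19-oate (4α-methyl, 4β-ester)
Conditions: NaH, THF, 0 °C; MeI, 0 °C to rt
Reagents that add atoms: iodomethane (19), CI
Why: C-Alkylation of the β-keto ester enolate, in which iodomethane should approach from the α face because the β face is screened by the axial C20 methyl (1,3-diaxial), gives the 4α-methyl 4β-ester, the usual outcome for 10β-methyl 3-oxo-4-carboalkoxy trans-decalins.

Step 11
Reactants: 20 methylated β-keto ester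
Product: 21 15-(TBDPS-oxy)labda-8(17),13E-diene-3β,19-diol
Conditions: LiAlH4, THF, 0 °C to reflux
Reagents that add atoms: none
Why: LiAlH4 reduction, in which axial hydride attack on the C3 ketone from the α face (the β face carries the axial C19 ester and the C20 methyl) should give the equatorial 3β-alcohol, while the tert-butyl ester is reduced to the C19 primary alcohol and alkenes and silyl ether are inert.

Step 12
Reactants: 21 3β,19-diol
Product: 22 3β-hydroxy-15-(TBDPS-oxy)labda-8(17),13E-dien-19-al
Conditions: TEMPO (10 mol %), PhI(OAc)2 (1.1 equiv), CH2Cl2, rt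
Reagents that add atoms: none
Why: Oxoammonium (TEMPO) oxidation with PhI(OAc)2 as terminal oxidant is selective for primary over secondary alcohols and should give the β-hydroxy aldehyde, which cannot enolise or dehydrate because C4 is quaternary.

Step 13
Reactants: 22 3β-hydroxy aldehyde; 23 acetic anhydride
Product: 24 3β-acetoxy-15-(TBDPS-oxy)labda-8(17),13E-dien-19-al
Conditions: pyridine, DMAP (cat.), CH2Cl2, rt
Reagents that add atoms: acetic anhydride (23), CC(=O)OC(C)=O
Why: DMAP-catalysed acetylation of the equatorial secondary alcohol under mild base, which the non-enolisable aldehyde and the silyl ether tolerate.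

Step 14
Reactants: 24 3β-acetoxy aldehyde silyl ether
Product: 25 (3S,4R,5R,9S,10R)-3-acetoxy-15-hydroxylabda-8(17),13E-dien-19-al (target)
Conditions: HF·pyridine, pyridine/THF, 0 °C to rt
Reagents that add atoms: none
Why: Fluoride-induced desilylation with buffered HF·pyridine should free the C15 allylic alcohol without affecting the acetate, the aldehyde or the acid-sensitive exocyclic alkene.

## Compound list

1 | (2E,6E)-farnesol | CC(C)=CCC/C(C)=C/CC/C(C)=C/CO | starting material
2 | tert-butyl(chloro)diphenylsilane | CC(C)(C)[Si](Cl)(c1ccccc1)c1ccccc1 | starting material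
3 | (2E,6E)-farnesyl TBDPS ether | CC(C)=CCC/C(C)=C/CC/C(C)=C/CO[Si](c1ccccc1)(c1ccccc1)C(C)(C)C | intermediate
4 | terminal bromohydrin of 3 (10-bromo-11-hydroxy, racemic) | CC(C)(O)C(Br)CC/C(C)=C/CC/C(C)=C/CO[Si](c1ccccc1)(c1ccccc1)C(C)(C)C | intermediate (not isolated)
5 | (2E,6E)-10,11-epoxyfarnesyl TBDPS ether (racemic at the epoxide carbon) | CC1(C)OC1CC/C(C)=C/CC/C(C)=C/CO[Si](c1ccccc1)(c1ccccc1)C(C)(C)C | intermediate
6 | (4E,8E)-10-(TBDPS-oxy)-4,8-dimethyldeca-4,8-dienal (formyl carbon = C5) | O=CCC/C(C)=C/CC/C(C)=C/CO[Si](c1ccccc1)(c1ccccc1)C(C)(C)C | intermediate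
7 | tert-butyl 2-(diethoxyphosphoryl)acetate | CCOP(=O)(CC(=O)OC(C)(C)C)OCC | starting material
8 | tert-butyl (2E,6E,10E)-12-(TBDPS-oxy)-6,10-dimethyldodeca-2,6,10-trienoate | CC(C)(C)OC(=O)/C=C/CC/C(C)=C/CC/C(C)=C/CO[Si](c1ccccc1)(c1ccccc1)C(C)(C)C | intermediate
9 | potassium trifluoro(vinyl)borate | [K+].C=C[B-](F)(F)F | starting material
10 | tert-butyl (3S,6E,10E)-12-(TBDPS-oxy)-6,10-dimethyl-3-vinyldodeca-6,10-dienoate | C=C[C@H](CC(=O)OC(C)(C)C)CC/C(C)=C/CC/C(C)=C/CO[Si](c1ccccc1)(c1ccccc1)C(C)(C)C | intermediate
11 | tert-butyl (3S,6E,10E)-3-acetyl-12-(TBDPS-oxy)-6,10-dimethyldodeca-6,10-dienoate | CC(=O)[C@H](CC(=O)OC(C)(C)C)CC/C(C)=C/CC/C(C)=C/CO[Si](c1ccccc1)(c1ccccc1)C(C)(C)C | intermediate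
12 | ring-B cyclohexanol: 1-methylcyclohexan-1-ol (C10) with the CH2CO2tBu arm on C5, the (E)-5-(TBDPS-oxy)-3-methylpent-3-enyl chain on C9 and an exocyclic methylene on C8; OH, C5 arm and C9 chain all cis (β) | C=C1CC[C@@H](CC(=O)OC(C)(C)C)[C@@](C)(O)[C@H]1CC/C(C)=C/CO[Si](c1ccccc1)(c1ccccc1)C(C)(C)C | intermediate
13 | methyl chlorooxoacetate | COC(=O)C(Cl)=O | starting material
14 | methyl oxalate (mixed diester) of 12 | C=C1CC[C@@H](CC(=O)OC(C)(C)C)[C@@](C)(OC(=O)C(=O)OC)[C@H]1CC/C(C)=C/CO[Si](c1ccccc1)(c1ccccc1)C(C)(C)C | intermediate (not isolated)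
15 | cesium oxalate (half-ester salt) of 12 | [Cs+].C=C1CC[C@@H](CC(=O)OC(C)(C)C)[C@@](C)(OC(=O)C([O-])=O)[C@H]1CC/C(C)=C/CO[Si](c1ccccc1)(c1ccccc1)C(C)(C)C | intermediate
16 | methyl acrylate | C=CC(=O)OC | starting material
17 | seco-diester: ring B with C10 bearing β-methyl and α-CH2CH2CO2Me, C5 bearing β-CH2CO2tBu, C9 bearing the β side chain, C8 methylene | C=C1CC[C@@H](CC(=O)OC(C)(C)C)[C@](C)(CCC(=O)OC)[C@H]1CC/C(C)=C/CO[Si](c1ccccc1)(c1ccccc1)C(C)(C)C | intermediate (not isolated)
18 | ring-A β-keto ester: tert-butyl 3-oxo trans-decalin-4-carboxylate with 5α-H, 10β-methyl, C4–H (drawn as keto form with equatorial ester; C4 epimers and enol interconvert) | C=C1CC[C@H]2[C@H](C(=O)OC(C)(C)C)C(=O)CC[C@]2(C)[C@H]1CC/C(C)=C/CO[Si](c1ccccc1)(c1ccccc1)C(C)(C)C | intermediate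
19 | iodomethane | CI | starting material
20 | tert-butyl 15-(TBDPS-oxy)-3-oxolabda-8(17),13E-dien-19-oate (4α-methyl, 4β-ester) | C=C1CC[C@H]2[C@@](C)(C(=O)OC(C)(C)C)C(=O)CC[C@]2(C)[C@H]1CC/C(C)=C/CO[Si](c1ccccc1)(c1ccccc1)C(C)(C)C | intermediate
21 | 15-(TBDPS-oxy)labda-8(17),13E-diene-3β,19-diol | C=C1CC[C@H]2[C@@](C)(CO)[C@@H](O)CC[C@]2(C)[C@H]1CC/C(C)=C/CO[Si](c1ccccc1)(c1ccccc1)C(C)(C)C | intermediate
22 | 3β-hydroxy-15-(TBDPS-oxy)labda-8(17),13E-dien-19-al | C=C1CC[C@H]2[C@@](C)(C=O)[C@@H](O)CC[C@]2(C)[C@H]1CC/C(C)=C/CO[Si](c1ccccc1)(c1ccccc1)C(C)(C)C | intermediate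
23 | acetic anhydride | CC(=O)OC(C)=O | starting material
24 | 3β-acetoxy-15-(TBDPS-oxy)labda-8(17),13E-dien-19-al | C=C1CC[C@H]2[C@@](C)(C=O)[C@@H](OC(C)=O)CC[C@]2(C)[C@H]1CC/C(C)=C/CO[Si](c1ccccc1)(c1ccccc1)C(C)(C)C | intermediate
25 | (3S,4R,5R,9S,10R)-3-acetoxy-15-hydroxylabda-8(17),13E-dien-19-al (CNP0185120.1) | C=C1CC[C@H]2[C@@](C)(C=O)[C@@H](OC(C)=O)CC[C@]2(C)[C@H]1CC/C(C)=C/CO | target

## Step count and risks

Total step count: 14. Longest linear sequence: 14 steps (fully linear from farnesol).

Steps most likely to fail:

1. **Step 9 (key step).** The acrylate may add to the β face of the C10 radical, or the radical may cyclise onto the C13=C14 alkene. In the alkoxide stage, residual hydroxide may hydrolyse the methyl ester, or the Claisen closure may revert or go in the wrong sense. Fallback: set out from 15 and couple it under the same photoredox conditions with N-methoxy-N-methylacrylamide, isolating the Weinreb amide F1. Ring A is then closed with LiHMDS (THF, −78 to 0 °C): the tert-butyl ester enolate acylates onto the amide through a stable chelated tetrahedral intermediate that can neither revert nor close the other way. Work-up gives 18, where the route is rejoined.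

2. **Step 7.** The Lewis acid may cleave the tert-butyl ester, ionise the allylic silyl ether or epimerise C5 through an aluminium enolate. The ketone may also be too weak an enophile, or the chair preference that makes C5 and C9 cis may be poor. Fallback: set out from 11 and carry out an ene-type allylic chlorination of the more electron-rich C8=C9 alkene (Ca(OCl)2, CO2, CH2Cl2/H2O) to give the allylic chloride F2 (chlorine on C9, C8=C17 methylene). CrCl2 in THF/DMF then generates the allylchromium species, which should add to the ketone through its more substituted terminus C9 (intramolecular Nozaki–Hiyama allylation, chair transition state, neutral conditions). This gives 12, where the route is rejoined.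

3. **Step 8.** Acylation of the hindered axial tertiary alcohol may be incomplete, or the tertiary oxalate may eliminate during salt formation. Fallback: set out from 12 and use the free alcohol directly in a titanium-catalysed dehydroxylative radical alkylation (Cp*TiCl3 cat., Zn, Et3SiCl, methyl acrylate, THF). Trivalent titanium removes the oxygen and releases the same C10 radical, so the diester 17 is obtained and isolated. KOtBu in THF then closes it to 18, where the route is rejoined; no new compound is made.

Further compounds
F1 | step 9 | Weinreb amide analogue of 17 (CH2CH2C(=O)N(OMe)Me arm on C10 in place of the methyl ester arm) | C=C1CC[C@@H](CC(=O)OC(C)(C)C)[C@](C)(CCC(=O)N(C)OC)[C@H]1CC/C(C)=C/CO[Si](c1ccccc1)(c1ccccc1)C(C)(C)C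
F2 | step 7 | allylic chloride from 11 (C9–Cl, C8=C17 methylene; mixture at C9) | CC(=O)[C@H](CC(=O)OC(C)(C)C)CCC(=C)C(Cl)CC/C(C)=C/CO[Si](c1ccccc1)(c1ccccc1)C(C)(C)C
F0 | step 8 | none | none
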